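## Retrosynthetic overview

1. The target is cut back to the C2-symmetric (3R,6R,3'R,6'R)-ε,ε-carotene-3,3'-diol by a neutral mono-oxidation of one allylic carbinol, so the base-labile 3-oxo ring appears only in the last step.
2. The C40 diol is cut at both C11=C12 bonds: two successive Wittig olefinations, through the C25 hydroxy aldehyde, join the central C10 trienedial to two molecules of one C15 hydroxy phosphonium salt.
3. The C15 diol comes from a trans-selective hydride reduction of a 3-oxo C15 dienoate, with the C3 carbinol centre set by C6.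
4. The 3-oxo dienoate comes from an electrochemical allylic C–H oxygenation (the key C3–O bond) of the C15 dienoate, itself made by Horner–Wadsworth–Emmons olefination of (R)-α-ionone.
5. No ring is built: both cyclohexene rings and the C6/C6' centres are bought in (R)-α-ionone.

Assumption: (R)-(+)-α-ionone of high enantiomeric purity (natural grade) is bought. Positions are given in carotenoid numbering (ring C1–C6, chain C7–C15, primes for the hydroxy half of the C40 compounds).

## Route

**Step 1**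
Reactants: 1 (R)-α-ionone, (3E)-4-[(1R)-2,6,6-trimethylcyclohex-2-en-1-yl]but-3-en-2-one; 2 triethyl phosphonoacetate
Product: 3 ethyl (2E,4E)-3-methyl-5-[(1R)-2,6,6-trimethylcyclohex-2-en-1-yl]penta-2,4-dienoate
Conditions: 2 (1.2 equiv), NaH (1.15 equiv), THF, 0 °C; then 1, 50 °C, 16 h; chromatography removes the minor (2Z) isomer
Reagents that add atoms: none
Why: Horner–Wadsworth–Emmons olefination of the methyl ketone with a stabilised phosphonate anion gives mainly the (2E) trisubstituted alkene, and the weakly basic anion leaves the bought C6–H stereocentre untouched.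

**Step 2**
Reactants: 3 ethyl (2E,4E)-3-methyl-5-[(1R)-2,6,6-trimethylcyclohex-2-en-1-yl]penta-2,4-dienoate
Product: 5 ethyl (2E,4E)-3-methyl-5-[(1R)-2,6,6-trimethyl-4-oxocyclohex-2-en-1-yl]penta-2,4-dienoate, via allylic tert-butyl peroxide 4 (not isolated)
Conditions: N-hydroxytetrachlorophthalimide (20 mol %), pyridine (2 equiv), t-BuOOH (1.5 equiv), LiClO4 (0.1 M), acetone, undivided cell, reticulated vitreous carbon anode and cathode, constant current 10 mA per mmol, rt
Reagents that add atoms: tert-butyl hydroperoxide, CC(C)(C)OO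
Why: Proposed new method: mediated anodic allylic C–H oxygenation on a substrate class where it has not been shown (a cyclohexene carrying a dienoate arm on a doubly allylic, epimerisable C–H stereocentre), in which the anodically formed tetrachlorophthalimide N-oxyl radical abstracts the electron-rich, unhindered C3–H (polarity matched) in preference to the hindered C6–H that is deactivated by the electron-poor dienoate, the allyl radical is capped at its secondary end by tert-butylperoxyl to give 4, and pyridine-promoted Kornblum–DeLaMare loss of tert-butanol gives the enone while the cathode releases H2, so the C3–O bond forms without base and C6 stays intact; the closest known reaction type is the N-hydroxyphthalimide-mediated electrochemical allylic C–H oxidation of simple terpene cyclohexenes to enones.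

**Step 3**
Reactants: 5 ethyl (2E,4E)-3-methyl-5-[(1R)-2,6,6-trimethyl-4-oxocyclohex-2-en-1-yl]penta-2,4-dienoate
Product: 7 (2E,4E)-5-[(1R,4R)-4-hydroxy-2,6,6-trimethylcyclohex-2-en-1-yl]-3-methylpenta-2,4-dien-1-ol, via trans hydroxy ester 6 (not isolated)
Conditions: LiBH(s-Bu)3 (1.1 equiv), THF, −78 °C, 1 h; then i-Bu2AlH (3.0 equiv), −78 to 0 °C; aq. KNaC4H4O6; chromatography removes the minor cis diol
Reagents that add atoms: none
Why: Substrate-controlled 1,2-hydride reduction in which the bulky borohydride attacks the C3 carbonyl anti to the axial C1 methyl group, that is from the face of the pseudo-axial C6 side chain, so the new hydroxyl ends trans to the chain (3R), after which i-Bu2AlH reduces the ester to the allylic alcohol in the same flask.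

**Step 4**
Reactants: 7 (2E,4E)-5-[(1R,4R)-4-hydroxy-2,6,6-trimethylcyclohex-2-en-1-yl]-3-methylpenta-2,4-dien-1-ol
Product: 8 [(2E,4E)-5-[(1R,4R)-4-hydroxy-2,6,6-trimethylcyclohex-2-en-1-yl]-3-methylpenta-2,4-dien-1-yl]triphenylphosphonium bromide
Conditions: Ph3P·HBr (1.05 equiv), MeOH, 0 °C to rt, 12 h; evaporate; triturate with Et2O/EtOAc
Reagents that add atoms: triphenylphosphine hydrobromide, [Br-].[PH+](c1ccccc1)(c1ccccc1)c1ccccc1
Why: Phosphonium salt formation by acid-promoted ionisation of the dienylic primary alcohol to a pentadienyl cation that Ph3P captures at the unhindered terminus, which is far faster than ionisation of the ring allylic alcohol under this weakly acidic reagent, so the C3 carbinol and both stereocentres are kept.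

**Step 5**
Reactants: 8 [(2E,4E)-5-[(1R,4R)-4-hydroxy-2,6,6-trimethylcyclohex-2-en-1-yl]-3-methylpenta-2,4-dien-1-yl]triphenylphosphonium bromide; 9 (2E,4E,6E)-2,7-dimethylocta-2,4,6-trienedial
Product: 10 (2E,4E,6E,8E,10E,12E)-13-[(1R,4R)-4-hydroxy-2,6,6-trimethylcyclohex-2-en-1-yl]-2,7,11-trimethyltrideca-2,4,6,8,10,12-hexaenal
Conditions: 9 (3.0 equiv), 8 (1.0 equiv, added over 2 h), 1,2-epoxybutane/EtOH 1:1, reflux, 6 h, argon, dark; chromatography; excess 9 recovered
Reagents that add atoms: none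
Why: Wittig olefination under base-free epoxide conditions (the epoxide takes up HBr and releases the ylide), in which the threefold excess of the dial and slow addition of the salt stop the reaction at the mono-olefinated C25 aldehyde, and any Z isomer at the new disubstituted double bond reverts to E on heating.

**Step 6**
Reactants: 10 (2E,4E,6E,8E,10E,12E)-13-[(1R,4R)-4-hydroxy-2,6,6-trimethylcyclohex-2-en-1-yl]-2,7,11-trimethyltrideca-2,4,6,8,10,12-hexaenal; 8 [(2E,4E)-5-[(1R,4R)-4-hydroxy-2,6,6-trimethylcyclohex-2-en-1-yl]-3-methylpenta-2,4-dien-1-yl]triphenylphosphonium bromide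
Product: 11 (3R,6R,3'R,6'R)-ε,ε-carotene-3,3'-diol (all-E)
Conditions: 8 (1.3 equiv), 1,2-epoxybutane/EtOH 1:1, reflux, 20 h, argon, dark; crystallise from CH2Cl2/hexane
Reagents that add atoms: none
Why: Second Wittig olefination under the same base-free epoxide conditions builds the remaining C11=C12 bond without touching the free allylic hydroxyls or the C6–H centres, and prolonged heating equilibrates the Z isomers so that the all-E diol crystallises.

**Step 7**
Reactants: 11 (3R,6R,3'R,6'R)-ε,ε-carotene-3,3'-diol (all-E)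
Product: 12 (3'R,6R,6'R)-3'-hydroxy-ε,ε-caroten-3-one (all-E), the target
Conditions: activated MnO2 (about 6 mass equiv, in portions), CH2Cl2, rt, dark, stopped near 55% conversion; chromatography; recovered 11 recycled
Reagents that add atoms: none
Why: Heterogeneous MnO2 oxidation of an allylic alcohol under neutral conditions turns one of the two equivalent C3 carbinols into the enone without touching the polyene or the base-labile C6–H, the mono-ketone being the main product at partial conversion (statistical, about 40–45% per pass).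

## Compound list

1 | (R)-α-ionone, (3E)-4-[(1R)-2,6,6-trimethylcyclohex-2-en-1-yl]but-3-en-2-one | CC1=CCCC(C)(C)[C@H]1/C=C/C(C)=O | starting material
2 | triethyl phosphonoacetate | CCOC(=O)CP(=O)(OCC)OCC | starting material
3 | ethyl (2E,4E)-3-methyl-5-[(1R)-2,6,6-trimethylcyclohex-2-en-1-yl]penta-2,4-dienoate | CC1=CCCC(C)(C)[C@H]1/C=C/C(C)=C/C(=O)OCC | intermediate
4 | ethyl (2E,4E)-5-[(1R)-4-(tert-butylperoxy)-2,6,6-trimethylcyclohex-2-en-1-yl]-3-methylpenta-2,4-dienoate (C4 epimers) | CC1=CC(OOC(C)(C)C)CC(C)(C)[C@H]1/C=C/C(C)=C/C(=O)OCC | intermediate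
5 | ethyl (2E,4E)-3-methyl-5-[(1R)-2,6,6-trimethyl-4-oxocyclohex-2-en-1-yl]penta-2,4-dienoate | CC1=CC(=O)CC(C)(C)[C@H]1/C=C/C(C)=C/C(=O)OCC | intermediate
6 | ethyl (2E,4E)-5-[(1R,4R)-4-hydroxy-2,6,6-trimethylcyclohex-2-en-1-yl]-3-methylpenta-2,4-dienoate | CC1=C[C@H](O)CC(C)(C)[C@H]1/C=C/C(C)=C/C(=O)OCC | intermediate
7 | (2E,4E)-5-[(1R,4R)-4-hydroxy-2,6,6-trimethylcyclohex-2-en-1-yl]-3-methylpenta-2,4-dien-1-ol | CC1=C[C@H](O)CC(C)(C)[C@H]1/C=C/C(C)=C/CO | intermediate
8 | [(2E,4E)-5-[(1R,4R)-4-hydroxy-2,6,6-trimethylcyclohex-2-en-1-yl]-3-methylpenta-2,4-dien-1-yl]triphenylphosphonium bromide | CC1=C[C@H](O)CC(C)(C)[C@H]1/C=C/C(C)=C/C[P+](c2ccccc2)(c3ccccc3)c4ccccc4.[Br-] | intermediate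
9 | (2E,4E,6E)-2,7-dimethylocta-2,4,6-trienedial | O=C/C(C)=C/C=C/C=C(C)/C=O | starting material
10 | (2E,4E,6E,8E,10E,12E)-13-[(1R,4R)-4-hydroxy-2,6,6-trimethylcyclohex-2-en-1-yl]-2,7,11-trimethyltrideca-2,4,6,8,10,12-hexaenal | CC1=C[C@H](O)CC(C)(C)[C@H]1/C=C/C(C)=C/C=C/C(C)=C/C=C/C=C(C)/C=O | intermediate
11 | (3R,6R,3'R,6'R)-ε,ε-carotene-3,3'-diol (all-E) | CC1=C[C@H](O)CC(C)(C)[C@H]1/C=C/C(C)=C/C=C/C(C)=C/C=C/C=C(C)/C=C/C=C(C)/C=C/[C@H]1C(C)=C[C@H](O)CC1(C)C | intermediate
12 | (3'R,6R,6'R)-3'-hydroxy-ε,ε-caroten-3-one (all-E) | CC1=CC(=O)CC(C)(C)[C@H]1/C=C/C(C)=C/C=C/C(C)=C/C=C/C=C(C)/C=C/C=C(C)/C=C/[C@H]1C(C)=C[C@H](O)CC1(C)C | target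

## Step count and risks

Total steps: 7. Longest linear sequence: 7 (1 → 3 → 5 → 7 → 8 → 10 → 11 → 12).

The three steps most likely to fail:

**Step 2 (the proposed new step).** The risk is attack at the doubly allylic C6–H or a stalled electrolysis. The fallback uses known oxygen-transposition chemistry that never makes a radical next to C6. It sets out from 3 and comes back at 5. m-CPBA (CH2Cl2, NaHCO3, 0 °C) epoxidises only the electron-rich ring alkene and gives the ring epoxide ethyl (2E,4E)-3-methyl-5-[(2R)-1,3,3-trimethyl-7-oxabicyclo[4.1.0]heptan-2-yl]penta-2,4-dienoate F1. NaSePh (from PhSeSePh and NaBH4, EtOH) opens it at the secondary carbon and gives the hydroxy selenide ethyl (2E,4E)-5-[(1R)-2-hydroxy-2,6,6-trimethyl-3-(phenylselanyl)cyclohexyl]-3-methylpenta-2,4-dienoate F2. H2O2 oxidation and selenoxide syn-elimination toward C3, the only side with β-hydrogens, gives the tertiary allylic alcohol ethyl (2E,4E)-5-[(1R)-2-hydroxy-2,6,6-trimethylcyclohex-3-en-1-yl]-3-methylpenta-2,4-dienoate F3. Pyridinium chlorochromate C5H5NH[CrO3Cl] in CH2Cl2 then effects the Babler–Dauben oxidative 1,3-transposition to enone 5.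

**Step 3.** The trans selectivity rests on a conformational argument, and the reduction may favour the cis alcohol. The fallback then takes the selectivity from an inversion instead of from the reduction. It sets out from 5 and comes back at 7. The hydride that proved cis-selective (LiBH(s-Bu)3 without the i-Bu2AlH stage, or NaBH4/CeCl3 in MeOH at −40 °C) gives the cis alcohol ethyl (2E,4E)-5-[(1R,4S)-4-hydroxy-2,6,6-trimethylcyclohex-2-en-1-yl]-3-methylpenta-2,4-dienoate F4. A Mitsunobu reaction (PPh3, diisopropyl azodicarboxylate, benzoic acid, THF, 0 °C) inverts C3 and gives the trans benzoate (1R,4R)-4-[(1E,3E)-5-ethoxy-3-methyl-5-oxopenta-1,3-dien-1-yl]-3,5,5-trimethylcyclohex-2-en-1-yl benzoate F5. i-Bu2AlH (5 equiv, CH2Cl2, −78 to 0 °C) cleaves the benzoate and reduces the ethyl ester in one operation to diol 7.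

**Step 7.** The mono-oxidation is statistical and may separate poorly or give too little product. The fallback differentiates the two ends before the second olefination. It sets out from 10 and comes back at 12. TBSCl and imidazole in DMF convert the C25 hydroxy aldehyde 10 into the silyl ether (2E,4E,6E,8E,10E,12E)-13-[(1R,4R)-4-[tert-butyl(dimethyl)silyl]oxy-2,6,6-trimethylcyclohex-2-en-1-yl]-2,7,11-trimethyltrideca-2,4,6,8,10,12-hexaenal F6. A Wittig reaction with salt 8 (1.3 equiv, 1,2-epoxybutane/EtOH, reflux) gives the mono-protected diol (3R,6R,3'R,6'R)-3'-[tert-butyl(dimethyl)silyl]oxy-ε,ε-caroten-3-ol F7. MnO2 (CH2Cl2, rt) oxidises the only free allylic hydroxyl completely and gives the silyl-protected ketone (3'R,6R,6'R)-3'-[tert-butyl(dimethyl)silyl]oxy-ε,ε-caroten-3-one F8. HF·pyridine in THF/pyridine at 0 °C removes the silyl group without base and gives 12.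

## Further compounds

F1 | step 2 | ethyl (2E,4E)-3-methyl-5-[(2R)-1,3,3-trimethyl-7-oxabicyclo[4.1.0]heptan-2-yl]penta-2,4-dienoate (epoxide epimers) | CC12OC1CCC(C)(C)[C@H]2/C=C/C(C)=C/C(=O)OCC
F2 | step 2 | ethyl (2E,4E)-5-[(1R)-2-hydroxy-2,6,6-trimethyl-3-(phenylselanyl)cyclohexyl]-3-methylpenta-2,4-dienoate (diastereomer mixture) | CC1(O)C([Se]c2ccccc2)CCC(C)(C)[C@H]1/C=C/C(C)=C/C(=O)OCC
F3 | step 2 | ethyl (2E,4E)-5-[(1R)-2-hydroxy-2,6,6-trimethylcyclohex-3-en-1-yl]-3-methylpenta-2,4-dienoate (C2 epimers) | CC1(O)C=CCC(C)(C)[C@H]1/C=C/C(C)=C/C(=O)OCC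
F4 | step 3 | ethyl (2E,4E)-5-[(1R,4S)-4-hydroxy-2,6,6-trimethylcyclohex-2-en-1-yl]-3-methylpenta-2,4-dienoate | CC1=C[C@@H](O)CC(C)(C)[C@H]1/C=C/C(C)=C/C(=O)OCC
F5 | step 3 | (1R,4R)-4-[(1E,3E)-5-ethoxy-3-methyl-5-oxopenta-1,3-dien-1-yl]-3,5,5-trimethylcyclohex-2-en-1-yl benzoate | CC1=C[C@H](OC(=O)c2ccccc2)CC(C)(C)[C@H]1/C=C/C(C)=C/C(=O)OCC
F6 | step 7 | (2E,4E,6E,8E,10E,12E)-13-[(1R,4R)-4-[tert-butyl(dimethyl)silyl]oxy-2,6,6-trimethylcyclohex-2-en-1-yl]-2,7,11-trimethyltrideca-2,4,6,8,10,12-hexaenal | CC1=C[C@H](O[Si](C)(C)C(C)(C)C)CC(C)(C)[C@H]1/C=C/C(C)=C/C=C/C(C)=C/C=C/C=C(C)/C=O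
F7 | step 7 | (3R,6R,3'R,6'R)-3'-[tert-butyl(dimethyl)silyl]oxy-ε,ε-caroten-3-ol (all-E) | CC1=C[C@H](O[Si](C)(C)C(C)(C)C)CC(C)(C)[C@H]1/C=C/C(C)=C/C=C/C(C)=C/C=C/C=C(C)/C=C/C=C(C)/C=C/[C@H]1C(C)=C[C@H](O)CC1(C)C
F8 | step 7 | (3'R,6R,6'R)-3'-[tert-butyl(dimethyl)silyl]oxy-ε,ε-caroten-3-one (all-E) | CC1=C[C@H](O[Si](C)(C)C(C)(C)C)CC(C)(C)[C@H]1/C=C/C(C)=C/C=C/C(C)=C/C=C/C=C(C)/C=C/C=C(C)/C=C/[C@H]1C(C)=CC(=O)CC1(C)C
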